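Kanzonol C is cut at the single bond between the enone β-carbon and C1 of ring B. C1 lies para to the C4 hydroxyl and meta to the C3 prenyl group of ring B, so it corresponds to the iodine-bearing carbon of 4-iodophenol after one ortho-prenylation. A Mizoroki–Heck arylation joins this iodide to the terminal carbon of a ring A aryl vinyl ketone and delivers the complete chalcone skeleton with its E double bond in one operation. The vinyl ketone carries the C3' prenyl group and methoxymethyl ethers on O2' and O4'; it is assembled regioselectively from resorcinol by two directed ortho-metalations. Acidic methanolysis then releases the target.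

Key step: step 6

Remark: alcohol 8 is prepared and used as the racemate, because its single stereocentre is destroyed in step 4; the target has no stereocentre, only the E enone double bond set in step 6.

Step 1
Reactants: 1 resorcinol
Product: 2 1,3-bis(methoxymethoxy)benzene
Conditions: NaH, MOMCl, DMF, 0 °C to rt
Reagents that add atoms: chloromethyl methyl ether (MOMCl), COCCl
Why: Williamson-type O-alkylation of the resorcinol bis-phenoxide with the reactive α-chloro ether gives the bis(methoxymethyl) ether, which serves as protecting group and as directing group for the next two steps.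

Step 2
Reactants: 2 1,3-bis(methoxymethoxy)benzene; 3 prenyl bromide
Product: 5 1,3-bis(methoxymethoxy)-2-(3-methylbut-2-enyl)benzene, via 2-lithio-1,3-bis(methoxymethoxy)benzene 4 (not isolated)
Conditions: n-BuLi, THF, 0 °C to rt; then CuBr·SMe2 (10 mol%), prenyl bromide, −78 °C to rt
Reagents that add atoms: none
Why: Directed ortho-metalation: both methoxymethoxy groups direct n-BuLi to the C2 position between them, and copper-catalysed allylic substitution of the resulting aryllithium at the primary carbon of prenyl bromide fixes the prenyl group between the two oxygens without regiochemical ambiguity.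

Step 3
Reactants: 5 1,3-bis(methoxymethoxy)-2-(3-methylbut-2-enyl)benzene; 6 acrolein
Product: 8 rac-1-[2,4-bis(methoxymethoxy)-3-(3-methylbut-2-enyl)phenyl]prop-2-en-1-ol, via 4-lithio-1,3-bis(methoxymethoxy)-2-prenylbenzene 7 (not isolated)
Conditions: n-BuLi, TMEDA, THF, −20 to 0 °C; then acrolein, −78 °C; aq. NH4Cl
Reagents that add atoms: none
Why: Directed ortho-metalation followed by carbonyl addition: the methoxymethoxy group directs lithiation to C4 (equivalent to C6 by symmetry), and the hard aryllithium adds 1,2 to acrolein at −78 °C to give the aryl vinyl carbinol, whose only stereocentre forms as a racemate and is erased by the oxidation in step 4.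

Step 4
Reactants: 8 rac-1-[2,4-bis(methoxymethoxy)-3-(3-methylbut-2-enyl)phenyl]prop-2-en-1-ol
Product: 9 1-[2,4-bis(methoxymethoxy)-3-(3-methylbut-2-enyl)phenyl]prop-2-en-1-one
Conditions: MnO2 (activated, excess), CH2Cl2, rt
Reagents that add atoms: none
Why: Allylic and benzylic alcohol oxidation with activated MnO2: the doubly activated carbinol should be oxidised under neutral heterogeneous conditions that leave the acetals and the prenyl olefin untouched, and the polymerisation-prone enone is filtered, concentrated cold and used directly.

Step 5
Reactants: 10 4-iodophenol; 3 prenyl bromide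
Product: 12 4-iodo-2-(3-methylbut-2-enyl)phenol, via sodium 4-iodophenoxide 11 (not isolated)
Conditions: NaH, toluene, 0 °C to rt; then prenyl bromide, rt
Reagents that add atoms: none
Why: Ortho-selective C-alkylation of a phenoxide: in non-polar toluene the sodium phenoxide reacts as a tight aggregate whose oxygen is shielded by the cation, so prenyl bromide is attacked through the ortho carbon, the para position being blocked by iodine, which survives these non-reducing conditions.

Step 6
Reactants: 9 1-[2,4-bis(methoxymethoxy)-3-(3-methylbut-2-enyl)phenyl]prop-2-en-1-one; 12 4-iodo-2-(3-methylbut-2-enyl)phenol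
Product: 13 Kanzonol C 2',4'-bis(methoxymethyl) ether
Conditions: Pd(OAc)2 (5 mol%), Bu4NCl, NaHCO3, DMF, 60 °C
Reagents that add atoms: none
Why: Under ligand-free conditions with a tetraalkylammonium chloride, Pd(OAc)2 is reduced in situ to zerovalent palladium, which undergoes oxidative addition to aryl iodide 12; the arylpalladium iodide then carbopalladates the vinyl group of 9 in a syn fashion with the aryl group delivered to the CH2 terminus, syn β-hydride elimination expels the enone, and NaHCO3 takes up HI and returns the catalyst to its zerovalent state. The closest known reaction type is the Mizoroki–Heck arylation of aryl vinyl ketones with aryl iodides to give chalcones. No ring closes and no stereocentre forms; the E geometry follows from elimination through the rotamer that holds the new aryl group and the aroyl group anti. The step needs β-regioselectivity, which the polarised, monosubstituted acryloyl acceptor secures, and chemoselectivity over both prenyl olefins, which are trisubstituted and insert far more slowly, the ring B prenyl group also being meta to the carbon–palladium bond and so out of reach for cyclisation. The methoxymethyl ether on O2' blocks oxa-Michael closure of 9 to a chroman-4-one, and the weak base keeps the phenol of 12 largely protonated, so that phenoxide addition to the enone should stay minor and reversible.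

Step 7
Reactants: 13 Kanzonol C 2',4'-bis(methoxymethyl) ether
Product: 14 Kanzonol C
Conditions: 3 M aq. HCl, MeOH, rt
Reagents that add atoms: none
Why: Acid-catalysed acetal exchange (methanolysis of the methoxymethyl ethers) releases both ring A phenols as dimethoxymethane forms, and at room temperature with close monitoring the reaction should be stopped before the prenylphenols cyclise to chromans or the 2'-hydroxychalcone closes to a flavanone.

Compound list
1 | resorcinol (benzene-1,3-diol) | Oc1cccc(O)c1 | starting material
2 | 1,3-bis(methoxymethoxy)benzene | COCOc1cccc(OCOC)c1 | intermediate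
3 | prenyl bromide (1-bromo-3-methylbut-2-ene) | CC(C)=CCBr | starting material
4 | 2-lithio-1,3-bis(methoxymethoxy)benzene | [Li]c1c(OCOC)cccc1OCOC | intermediate
5 | 1,3-bis(methoxymethoxy)-2-(3-methylbut-2-enyl)benzene | COCOc1cccc(OCOC)c1CC=C(C)C | intermediate
6 | acrolein (prop-2-enal) | C=CC=O | starting material
7 | 4-lithio-1,3-bis(methoxymethoxy)-2-(3-methylbut-2-enyl)benzene | [Li]c1ccc(OCOC)c(CC=C(C)C)c1OCOC | intermediate
8 | rac-1-[2,4-bis(methoxymethoxy)-3-(3-methylbut-2-enyl)phenyl]prop-2-en-1-ol | C=CC(O)c1ccc(OCOC)c(CC=C(C)C)c1OCOC | intermediate
9 | 1-[2,4-bis(methoxymethoxy)-3-(3-methylbut-2-enyl)phenyl]prop-2-en-1-one | C=CC(=O)c1ccc(OCOC)c(CC=C(C)C)c1OCOC | intermediate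
10 | 4-iodophenol | Oc1ccc(I)cc1 | starting material
11 | sodium 4-iodophenoxide | [Na+].[O-]c1ccc(I)cc1 | intermediate
12 | 4-iodo-2-(3-methylbut-2-enyl)phenol | CC(C)=CCc1cc(I)ccc1O | intermediate
13 | Kanzonol C 2',4'-bis(methoxymethyl) ether, (E)-1-[2,4-bis(methoxymethoxy)-3-(3-methylbut-2-enyl)phenyl]-3-[4-hydroxy-3-(3-methylbut-2-enyl)phenyl]prop-2-en-1-one | COCOc1ccc(C(=O)/C=C/c2ccc(O)c(CC=C(C)C)c2)c(OCOC)c1CC=C(C)C | intermediate
14 | Kanzonol C, (E)-1-[2,4-dihydroxy-3-(3-methylbut-2-enyl)phenyl]-3-[4-hydroxy-3-(3-methylbut-2-enyl)phenyl]prop-2-en-1-one | CC(C)=CCc1cc(/C=C/C(=O)c2ccc(O)c(CC=C(C)C)c2O)ccc1O | target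

Total step count: 7. Longest linear sequence: 6 steps (steps 1, 2, 3, 4, 6, 7 from resorcinol); step 5 is a one-step branch from 4-iodophenol.

Steps most likely to fail

Step 6 (Heck coupling). What may go wrong: polymerisation of the aryl vinyl ketone under warm basic conditions before it is arylated, reversible conjugate addition of the phenoxide to the enone, and deactivation of the ligand-free catalyst to palladium black with the electron-rich iodide. Fallback by aldol chemistry, setting out from 5 and 12 and rejoining the route at 14: lithiation of 5 as in step 3 (through 7) and quenching with N-methoxy-N-methylacetamide should give 1-[2,4-bis(methoxymethoxy)-3-(3-methylbut-2-enyl)phenyl]ethanone F1. Phenol 12 is capped (MOMCl, NaH, DMF) as 4-iodo-1-(methoxymethoxy)-2-(3-methylbut-2-enyl)benzene F2; iodine–lithium exchange (n-BuLi, THF, −78 °C) gives [4-(methoxymethoxy)-3-(3-methylbut-2-enyl)phenyl]lithium F3, which is formylated in the same flask with DMF to 4-(methoxymethoxy)-3-(3-methylbut-2-enyl)benzaldehyde F4. Claisen–Schmidt condensation of F1 with F4 (KOH, EtOH–H2O, rt) should give Kanzonol C tris(methoxymethyl) ether F5 as the E enone, and the conditions of step 7 convert F5 into 14.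

Step 3 (second metalation and acrolein trapping). What may go wrong: deprotonation at the benzylic and allylic methylene of the prenyl group competing with ring lithiation, and conjugate addition to acrolein or its anionic polymerisation. Ring lithiation is expected to win, because the two flanking methoxymethoxy groups twist the prenyl methylene out of conjugation with the ring. Fallback by electrophilic formylation, setting out from 5 and rejoining at 8: methanolysis of 5 (HCl, MeOH, rt) gives 2-(3-methylbut-2-enyl)benzene-1,3-diol F6; magnesium-mediated ortho-formylation (MgCl2, Et3N, paraformaldehyde, MeCN, reflux) should give 2,4-dihydroxy-3-(3-methylbut-2-enyl)benzaldehyde F7, both open ortho positions being equivalent; reprotection (MOMCl, NaH, DMF) gives 2,4-bis(methoxymethoxy)-3-(3-methylbut-2-enyl)benzaldehyde F8; addition of vinylmagnesium bromide (THF, −78 to 0 °C) then gives 8.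

Step 5 (ortho-prenylation of the phenoxide). What may go wrong: O-alkylation to the prenyl ether and a second ortho-alkylation outrunning the desired mono C-alkylation in the heterogeneous slurry. Fallback by rearrangement and metathesis, setting out from 10 and rejoining at 12: O-allylation (allyl bromide, K2CO3, acetone, reflux) gives 1-iodo-4-(prop-2-enyloxy)benzene F9; aromatic Claisen rearrangement (N,N-diethylaniline, 190 °C) gives 4-iodo-2-(prop-2-enyl)phenol F10; cross-metathesis with excess 2-methylbut-2-ene (second-generation Grubbs catalyst, CH2Cl2, 40 °C) should convert the allyl into the prenyl group and give 12.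

Further compounds
F1 | step 6 | 1-[2,4-bis(methoxymethoxy)-3-(3-methylbut-2-enyl)phenyl]ethanone | CC(=O)c1ccc(OCOC)c(CC=C(C)C)c1OCOC
F2 | step 6 | 4-iodo-1-(methoxymethoxy)-2-(3-methylbut-2-enyl)benzene | COCOc1ccc(I)cc1CC=C(C)C
F3 | step 6 | [4-(methoxymethoxy)-3-(3-methylbut-2-enyl)phenyl]lithium | [Li]c1ccc(OCOC)c(CC=C(C)C)c1
F4 | step 6 | 4-(methoxymethoxy)-3-(3-methylbut-2-enyl)benzaldehyde | COCOc1ccc(C=O)cc1CC=C(C)C
F5 | step 6 | Kanzonol C tris(methoxymethyl) ether | COCOc1ccc(/C=C/C(=O)c2ccc(OCOC)c(CC=C(C)C)c2OCOC)cc1CC=C(C)C
F6 | step 3 | 2-(3-methylbut-2-enyl)benzene-1,3-diol | CC(C)=CCc1c(O)cccc1O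
F7 | step 3 | 2,4-dihydroxy-3-(3-methylbut-2-enyl)benzaldehyde | CC(C)=CCc1c(O)ccc(C=O)c1O
F8 | step 3 | 2,4-bis(methoxymethoxy)-3-(3-methylbut-2-enyl)benzaldehyde | COCOc1ccc(C=O)c(OCOC)c1CC=C(C)C
F9 | step 5 | 1-iodo-4-(prop-2-enyloxy)benzene | C=CCOc1ccc(I)cc1
F10 | step 5 | 4-iodo-2-(prop-2-enyl)phenol | C=CCc1cc(I)ccc1O
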